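**Retrosynthetic overview**
1. Target 22 ⇐ global debenzylation of flavan-3-ol 21 ⇐ hydroboration–oxidation of the 2,4-diaryl-4H-chromene 19 anti to its C4 aryl group (sets C2 and C3 from C4).
2. Key disconnection: upper ring C of 19 is opened at O1–C8a and at C3–C4, a [3+3] annulation of an O1–C2–C3 enolate (β-keto acid 16, carboxyl as traceless activator) with a C4–C4a–C8a dielectrophile.
3. Enabling feature: in ring A the C7 oxygen is para to C4a, so C7–OH/C4 can be a para-quinone methide (C7=O, exocyclic C4a=C4) with electrophilic C4, while C8a, ortho to C4a, carries Br for C–O coupling with the enolate oxygen.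
4. The quinone methide precursor 10 comes from 8-lithiated hexa-O-benzyl-(+)-gallocatechin and 2-bromo-4-silyloxybenzaldehyde; C8 bromination fixes the 4→8 interflavan regiochemistry.
5. Ring order: all rings of the lower unit and rings A and B of the upper unit are bought; upper ring C is the only ring made (step 9).

Key step: step 9

Assumption: (+)-gallocatechin (2R,3S) and (+)-dihydrorobinetin are taken as purchasable, and whichever squaramide (quinine- or quinidine-derived) gives the 4S epimer is used in step 9.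

Abbreviations in names: TBP = 3,4,5-tris(benzyloxy)phenyl; GC-8-yl = (2R,3S)-3,5,7-tris(benzyloxy)-2-(TBP)chroman-8-yl.

Step 1
Reactants: 1 (+)-gallocatechin
Product: 2 (2R,3S)-5,7-bis(benzyloxy)-2-(TBP)chroman-3-ol
Conditions: BnBr (5.5 equiv), K2CO3, DMF, 0 °C to rt, argon
Reagents that add atoms: benzyl bromide, BrCc1ccccc1
Why: Williamson O-benzylation with carbonate should cap the five phenols and leave the secondary 3-OH free, without touching the two existing stereocenters.

Step 2
Reactants: 2 penta-O-benzyl-gallocatechin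
Product: 3 (2R,3S)-3,5,7-tris(benzyloxy)-2-(TBP)chromane
Conditions: NaH, BnBr, Bu4NI (cat.), DMF, 0 °C to rt
Reagents that add atoms: benzyl bromide, BrCc1ccccc1
Why: Williamson benzylation of the sodium alkoxide removes the last acidic proton before the lithiation.

Step 3
Reactants: 3 hexa-O-benzyl-gallocatechin
Product: 4 (2R,3S)-3,5,7-tris(benzyloxy)-8-bromo-2-(TBP)chromane
Conditions: NBS (1.0 equiv), CH2Cl2, −78 to 0 °C
Reagents that add atoms: N-bromosuccinimide, O=C1CCC(=O)N1Br
Why: Electrophilic aromatic bromination should occur at C8 of the phloroglucinol-type ring, the most nucleophilic position of 5,7-di-O-benzyl flavans, which fixes the later 4→8 linkage.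

Step 4
Reactants: 5 2-bromo-4-hydroxybenzaldehyde
Product: 6 2-bromo-4-(tert-butyldimethylsilyloxy)benzaldehyde
Conditions: TBSCl, imidazole, DMF, rt
Reagents that add atoms: tert-butyldimethylsilyl chloride, C[Si](C)(Cl)C(C)(C)C
Why: Imidazole-mediated silylation masks the phenol as a fluoride-labile ether that tolerates an aryllithium at −78 °C.

Step 5
Reactants: 4 8-bromo-hexa-O-benzyl-gallocatechin; 6 silylated aldehyde
Product: 8 [2-bromo-4-(tert-butyldimethylsilyloxy)phenyl](GC-8-yl)methanol (both carbinol epimers), via 8-lithio flavan 7 (not isolated)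
Conditions: n-BuLi (1.05 equiv), THF, −78 °C; then 6, −78 °C; aq. NH4Cl
Reagents that add atoms: none
Why: Bromine–lithium exchange is faster than benzylic deprotonation and the aryllithium should add 1,2 to the aldehyde before it exchanges with the aldehyde's own bromide; the carbinol center needs no control because it becomes sp2 in step 9.

Step 6
Reactants: 8 silylated benzhydrol
Product: 10 3-bromo-4-[(4-methylphenylsulfonyl)(GC-8-yl)methyl]phenol (both epimers at the sulfonyl carbon), via free phenol 9 (not isolated)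
Conditions: TBAF, AcOH, THF, 0 °C; then TolSO2Na, HCO2H, H2O–THF, rt
Reagents that add atoms: sodium p-toluenesulfinate, Cc1ccc(cc1)S(=O)[O-].[Na+]
Why: Buffered fluoride desilylation frees the para phenol, and acid-promoted SN1 substitution of the doubly activated benzhydrol by sulfinate sulfur gives the sulfone, the usual storable precursor of a para-quinone methide.

Step 7
Reactants: 11 3,4,5-tris(benzyloxy)benzoic acid; 12 potassium ethyl malonate
Product: 15 ethyl 3-oxo-3-(TBP)propanoate, via acyl imidazolide 13 (not isolated), via acylmalonic half ester 14 (not isolated)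
Conditions: CDI, THF, rt; then 12, MgCl2, Et3N, MeCN, rt to 50 °C; 1 M HCl
Reagents that add atoms: none
Why: Masamune–Brooks homologation, in which the magnesium enolate of the malonate half ester is C-acylated by the acyl imidazolide and the adduct loses CO2 on acidic work-up.

Step 8
Reactants: 15 β-keto ester
Product: 16 3-oxo-3-(TBP)propanoic acid
Conditions: NaOH (1 M aq.), THF–EtOH, rt; then 1 M HCl, 0 °C; used at once
Reagents that add atoms: sodium hydroxide, [Na+].[OH-]
Why: Saponification followed by cold acidification gives the β-keto acid, which is kept cold and used directly to avoid early decarboxylation.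

Step 9
Reactants: 10 sulfone; 16 β-keto acid
Product: 19 (4S)-4-(GC-8-yl)-2-(TBP)-4H-chromen-7-ol, via quinone methide 17 (not isolated), via ketone 18 (not isolated)
Conditions: quinine- or quinidine-derived 3,5-bis(trifluoromethyl)phenyl squaramide (10 mol %, the one that leads to the 4S epimer of 19), Cs2CO3, toluene, 0 °C to rt; then CuI (10 mol %), 1,10-phenanthroline (20 mol %), Cs2CO3, DMF added, 100 °C, 0.02 M
Reagents that add atoms: none
Why: Proposed new method: base expels sulfinate from the phenoxide of 10 to give the para-quinone methide 17, whose methide carbon C4 is attacked by the enol carbon C3 of 16 in a decarboxylative 1,6-addition (C3–C4 bond, ring A re-aromatised, CO2 lost) to give ketone 18, and after CuI and ligand are added and the flask is heated the enolate oxygen of 18 is arylated by the C8a bromide (O1–C8a bond) to give the flav-2-ene 19. The closest known reaction types are the bifunctional-amine-catalysed decarboxylative addition of β-keto acids to quinone methides made in situ from sulfones, and the copper-catalysed domino C-benzylation/O-arylation of 1,3-dicarbonyls with 2-bromobenzyl bromides to 4H-chromenes; their merger on a ring-brominated para-quinone methide with a simple aryl ketone enolate is new. Ring C closes by Ullmann-type C–O reductive elimination at copper, formally a 6-exo attack of the enolate oxygen on C8a. C4 is the only new stereocenter and is set by the catalyst, whose squaramide NH groups bind the quinone carbonyl while the protonated quinuclidine holds the enolate over one face of the methide (4S in 19, 3R in 18). The step needs C-attack rather than O-attack of the enolate on the methide (soft 1,6-addition driven by aromatisation), O-arylation rather than C-arylation (the latter would close a four-membered ring) and intramolecular coupling in preference to arylation of the ring A phenoxide (dilution and the hindered bromide next to the branched C4).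

Step 10
Reactants: 19 flav-2-ene
Product: 21 (2R,3S,4S)-4-(GC-8-yl)-2-(TBP)chromane-3,7-diol, via alkylborane 20 (not isolated)
Conditions: BH3·THF (4 equiv), THF, 0 °C to rt; then NaOH aq., H2O2, 0 °C
Reagents that add atoms: hydrogen peroxide, OO
Why: Brown hydroboration of the cyclic enol ether should place boron on C3 and hydrogen on C2 in a syn fashion from the face opposite the bulky C4 aryl group, and oxidation with retention then gives the 2,3-trans-3,4-trans flavan-3-ol.

Step 11
Reactants: 21 nona-O-benzyl biflavanoid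
Product: 22 robinetinidol-(4alpha,8)-gallocatechin
Conditions: H2 (1 atm), Pd(OH)2/C, THF–MeOH, rt
Reagents that add atoms: none
Why: Hydrogenolysis over Pearlman's catalyst should remove all nine benzyl ethers under conditions that leave the flavan C2–O bonds and the interflavan bond intact.

**Compound list**
1 | (+)-gallocatechin, (2R,3S) | Oc1cc(O)c2c(c1)O[C@H](c1cc(O)c(O)c(O)c1)[C@@H](O)C2 | starting material
2 | (2R,3S)-5,7-bis(benzyloxy)-2-(TBP)chroman-3-ol | c1c(OCc3ccccc3)cc(OCc3ccccc3)c2c1O[C@H](c1cc(OCc3ccccc3)c(OCc3ccccc3)c(OCc3ccccc3)c1)[C@@H](O)C2 | intermediate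
3 | (2R,3S)-3,5,7-tris(benzyloxy)-2-(TBP)chromane | c1c(OCc3ccccc3)cc(OCc3ccccc3)c2c1O[C@H](c1cc(OCc3ccccc3)c(OCc3ccccc3)c(OCc3ccccc3)c1)[C@@H](OCc3ccccc3)C2 | intermediate
4 | (2R,3S)-3,5,7-tris(benzyloxy)-8-bromo-2-(TBP)chromane | Brc1c(OCc3ccccc3)cc(OCc3ccccc3)c2c1O[C@H](c1cc(OCc3ccccc3)c(OCc3ccccc3)c(OCc3ccccc3)c1)[C@@H](OCc3ccccc3)C2 | intermediate
5 | 2-bromo-4-hydroxybenzaldehyde | O=Cc1ccc(O)cc1Br | starting material
6 | 2-bromo-4-(tert-butyldimethylsilyloxy)benzaldehyde | O=Cc1ccc(O[Si](C)(C)C(C)(C)C)cc1Br | intermediate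
7 | 8-lithio derivative of 3 | [Li]c1c(OCc3ccccc3)cc(OCc3ccccc3)c2c1O[C@H](c1cc(OCc3ccccc3)c(OCc3ccccc3)c(OCc3ccccc3)c1)[C@@H](OCc3ccccc3)C2 | intermediate (not isolated)
8 | [2-bromo-4-(tert-butyldimethylsilyloxy)phenyl](GC-8-yl)methanol, carbinol epimers | OC(c1ccc(O[Si](C)(C)C(C)(C)C)cc1Br)c1c(OCc3ccccc3)cc(OCc3ccccc3)c2c1O[C@H](c1cc(OCc3ccccc3)c(OCc3ccccc3)c(OCc3ccccc3)c1)[C@@H](OCc3ccccc3)C2 | intermediate
9 | (2-bromo-4-hydroxyphenyl)(GC-8-yl)methanol | OC(c1ccc(O)cc1Br)c1c(OCc3ccccc3)cc(OCc3ccccc3)c2c1O[C@H](c1cc(OCc3ccccc3)c(OCc3ccccc3)c(OCc3ccccc3)c1)[C@@H](OCc3ccccc3)C2 | intermediate (not isolated)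
10 | 3-bromo-4-[(4-methylphenylsulfonyl)(GC-8-yl)methyl]phenol, epimers at the sulfonyl carbon | Cc1ccc(cc1)S(=O)(=O)C(c1ccc(O)cc1Br)c1c(OCc3ccccc3)cc(OCc3ccccc3)c2c1O[C@H](c1cc(OCc3ccccc3)c(OCc3ccccc3)c(OCc3ccccc3)c1)[C@@H](OCc3ccccc3)C2 | intermediate
11 | 3,4,5-tris(benzyloxy)benzoic acid | OC(=O)c1cc(OCc2ccccc2)c(OCc2ccccc2)c(OCc2ccccc2)c1 | starting material
12 | potassium ethyl malonate | CCOC(=O)CC(=O)[O-].[K+] | starting material
13 | 1-[3,4,5-tris(benzyloxy)benzoyl]imidazole | O=C(n1ccnc1)c1cc(OCc2ccccc2)c(OCc2ccccc2)c(OCc2ccccc2)c1 | intermediate (not isolated)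
14 | 2-(ethoxycarbonyl)-3-oxo-3-(TBP)propanoic acid | CCOC(=O)C(C(=O)O)C(=O)c1cc(OCc2ccccc2)c(OCc2ccccc2)c(OCc2ccccc2)c1 | intermediate (not isolated)
15 | ethyl 3-oxo-3-(TBP)propanoate | CCOC(=O)CC(=O)c1cc(OCc2ccccc2)c(OCc2ccccc2)c(OCc2ccccc2)c1 | intermediate
16 | 3-oxo-3-(TBP)propanoic acid | OC(=O)CC(=O)c1cc(OCc2ccccc2)c(OCc2ccccc2)c(OCc2ccccc2)c1 | intermediate
17 | 3-bromo-4-[(GC-8-yl)methylidene]cyclohexa-2,5-dien-1-one, alkene geometry open | O=C5C=CC(=Cc1c(OCc3ccccc3)cc(OCc3ccccc3)c2c1O[C@H](c1cc(OCc3ccccc3)c(OCc3ccccc3)c(OCc3ccccc3)c1)[C@@H](OCc3ccccc3)C2)C(Br)=C5 | intermediate (not isolated)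
18 | (3R)-3-(2-bromo-4-hydroxyphenyl)-3-(GC-8-yl)-1-(TBP)propan-1-one | Oc1ccc(c(Br)c1)[C@H](CC(=O)c1cc(OCc3ccccc3)c(OCc3ccccc3)c(OCc3ccccc3)c1)c1c(OCc3ccccc3)cc(OCc3ccccc3)c2c1O[C@H](c1cc(OCc3ccccc3)c(OCc3ccccc3)c(OCc3ccccc3)c1)[C@@H](OCc3ccccc3)C2 | intermediate (not isolated)
19 | (4S)-4-(GC-8-yl)-2-(TBP)-4H-chromen-7-ol | Oc1ccc2c(c1)OC(c1cc(OCc3ccccc3)c(OCc3ccccc3)c(OCc3ccccc3)c1)=C[C@@H]2c1c(OCc3ccccc3)cc(OCc3ccccc3)c2c1O[C@H](c1cc(OCc3ccccc3)c(OCc3ccccc3)c(OCc3ccccc3)c1)[C@@H](OCc3ccccc3)C2 | intermediate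
20 | alkylborane: 21 with BH2 in place of the 3-OH, same spatial arrangement | Oc1ccc2c(c1)O[C@H](c1cc(OCc3ccccc3)c(OCc3ccccc3)c(OCc3ccccc3)c1)[C@@H](B)[C@@H]2c1c(OCc3ccccc3)cc(OCc3ccccc3)c2c1O[C@H](c1cc(OCc3ccccc3)c(OCc3ccccc3)c(OCc3ccccc3)c1)[C@@H](OCc3ccccc3)C2 | intermediate (not isolated)
21 | (2R,3S,4S)-4-(GC-8-yl)-2-(TBP)chromane-3,7-diol | Oc1ccc2c(c1)O[C@H](c1cc(OCc3ccccc3)c(OCc3ccccc3)c(OCc3ccccc3)c1)[C@@H](O)[C@@H]2c1c(OCc3ccccc3)cc(OCc3ccccc3)c2c1O[C@H](c1cc(OCc3ccccc3)c(OCc3ccccc3)c(OCc3ccccc3)c1)[C@@H](OCc3ccccc3)C2 | intermediate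
22 | robinetinidol-(4alpha,8)-gallocatechin, upper unit (2R,3S,4S), lower unit (2R,3S) | Oc1ccc2c(c1)O[C@H](c1cc(O)c(O)c(O)c1)[C@@H](O)[C@@H]2c1c(O)cc(O)c2c1O[C@H](c1cc(O)c(O)c(O)c1)[C@@H](O)C2 | target

**Totals and risks**
Total step count: 11. Longest linear sequence: 8 steps (1, 2, 3, 5, 6, 9, 10, 11).

Steps most likely to fail:

Step 9 (Proposed new method). Catalyst control of the methide face may be weak next to the remote chiral lower unit, the 1,6-addition to the hindered methide may be slow enough for the quinone methide to oligomerise, and the ring A phenoxide may be arylated intermolecularly in the copper stage. The fallback uses known chemistry, sets out from 1 and comes back at 22: commercial (+)-dihydrorobinetin F1 is reduced with NaBH4 in ethanol to the flavan-3,4-diol leucorobinetinidin F2, which is condensed with 1 in dilute aqueous HCl at room temperature. The C4 benzylic cation of F2, stabilised by the same para C7 oxygen, should be captured by C8 of gallocatechin mainly trans to the 3-OH. The 4→6 regioisomer and the 4-epimer would be removed by chromatography to give 22 directly.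

Step 10. The β-aryloxy alkylborane may undergo β-elimination with opening of ring C, or borane may partly attack the face syn to the C4 aryl group. The fallback sets out from 19 and comes back at 21: Upjohn dihydroxylation (OsO4 cat., NMO) anti to the C4 aryl group should give the 2,3-cis-diol hemiketal F3. Ionic reduction of its hemiketal carbon with Et3SiH and BF3·OEt2 at −40 °C, by axial hydride delivery to the 2-aryl oxocarbenium ion as in C-aryl glycoside synthesis, should give the all-trans flavan-3-ol 21.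

Step 5. Bromine–lithium exchange may scramble onto the bromide of the aldehyde partner, or the hindered aryllithium may be quenched before it adds. The fallback reverses the polarity, sets out from 4 and comes back at 8: the lithio species 7 is trapped with DMF to give the 8-carbaldehyde F4. Commercial 3-bromo-4-iodophenol F5 is silylated (TBSCl, imidazole) to its silyl ether F6, which undergoes selective iodine–magnesium exchange with i-PrMgCl·LiCl at −40 °C to the arylmagnesium chloride F7. Addition of F7 to F4 should give 8.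

Further compounds
F1 | step 9 | (+)-dihydrorobinetin, (2R,3R), purchased | Oc1ccc2c(c1)O[C@H](c1cc(O)c(O)c(O)c1)[C@@H](O)C2=O
F2 | step 9 | leucorobinetinidin, (2R,3S,4R)-flavan-3,4-diol | Oc1ccc2c(c1)O[C@H](c1cc(O)c(O)c(O)c1)[C@@H](O)[C@@H]2O
F3 | step 10 | 2,3-cis-2,3-dihydroxy hemiketal of 19, both hydroxyls anti to the C4 aryl group | Oc1ccc2c(c1)O[C@](O)(c1cc(OCc3ccccc3)c(OCc3ccccc3)c(OCc3ccccc3)c1)[C@@H](O)[C@@H]2c1c(OCc3ccccc3)cc(OCc3ccccc3)c2c1O[C@H](c1cc(OCc3ccccc3)c(OCc3ccccc3)c(OCc3ccccc3)c1)[C@@H](OCc3ccccc3)C2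
F4 | step 5 | (2R,3S)-3,5,7-tris(benzyloxy)-2-(TBP)chromane-8-carbaldehyde | O=Cc1c(OCc3ccccc3)cc(OCc3ccccc3)c2c1O[C@H](c1cc(OCc3ccccc3)c(OCc3ccccc3)c(OCc3ccccc3)c1)[C@@H](OCc3ccccc3)C2
F5 | step 5 | 3-bromo-4-iodophenol, purchased | Oc1ccc(I)c(Br)c1
F6 | step 5 | (3-bromo-4-iodophenoxy)(tert-butyl)dimethylsilane | CC(C)(C)[Si](C)(C)Oc1ccc(I)c(Br)c1
F7 | step 5 | [2-bromo-4-(tert-butyldimethylsilyloxy)phenyl]magnesium chloride | CC(C)(C)[Si](C)(C)Oc1ccc([Mg]Cl)c(Br)c1
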